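The readings were computed for substances that don't exist.

There was far more starting complex than incoming ligand in west, 2.0 M against portions of 0.0500 M, so I followed one molecule of incoming ligand through that flask.

| flask | starting complex | incoming ligand | remark | time |
|---|---|---|---|---|
| eta | 0.37 M | 0.55 M (in portions, 4) | run made earlier; portions every 6.0 h |  |
| beta | 1.1 M | 0.55 M (in portions, 4) | run made earlier; portions every 6.0 h |  |
| zeta | 1.9 M | 0.55 M (in portions, 4) | run made earlier; portions every 6.0 h |  |
| gamma | 0.50 M | 0.41 M (in portions, 4) | run made earlier; portions every 6.0 h |  |
| north | 0.50 M | 0.200 M (in portions, 4) | the portions of incoming ligand follow each other after 4.0 h, the first at the start | 30 h |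
| west | 2.0 M | 0.200 M (in portions, 4) | the portions of incoming ligand follow each other after 6.0 h, the first at the start | 30 h |
| north-west | 2.0 M | 1.20 M (in portions, 4) | the portions of incoming ligand follow each other after 6.0 h, the first at the start | 30 h |
| north-east | 2.0 M | 0.800 M (in portions, 4) | the portions of incoming ligand follow each other after 12 h, the first at the start | 30 h |
| south-east | 0.50 M | 0.550 M (in portions, 4) | the portions of incoming ligand follow each other after 6.0 h, the first at the start | 30 h |

| run | time / h | complex with one exchanged / % | starting complex / % |
|---|---|---|---|
| eta | 2.50 | 2.4 | 96.8 |
| eta | 6.00 | 5.8 | 93.9 |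
| eta | 12.0 | 14.0 | 87.3 |
| eta | 30.0 | 38.6 | 63.0 |
| beta | 2.50 | 4.2 | 96.9 |
| beta | 6.00 | 3.4 | 96.6 |
| beta | 12.0 | 12.9 | 90.0 |
| beta | 30.0 | 31.1 | 69.6 |
| zeta | 4.00 | 4.1 | 96.5 |
| zeta | 10.0 | 7.3 | 92.9 |
| zeta | 20.0 | 16.6 | 83.5 |
| zeta | 30.0 | 23.6 | 77.6 |
| gamma | 2.50 | 3.4 | 98.2 |
| gamma | 6.00 | 5.1 | 96.3 |
| gamma | 12.0 | 10.7 | 87.5 |
| gamma | 30.0 | 29.1 | 69.0 |

(each reading ± 1 percentage point)

* the flasks put in order of amount of complex with one exchanged, in percent of the starting complex charged, best first, at 30 h (north / west / north-west / north-east / south-east)
* the same order at 5.0 d (north / west / north-west / north-east / south-east)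
* the amount of complex with one exchanged, in percent of the starting complex charged of the flask you put first, at 30 h
* the amount of complex with one exchanged, in percent of the starting complex charged of the flask you put last, at 30 h

- percentages count the whole charge, also what has not yet gone in

I took incoming ligand as the limiting reagent of west, with one molecule per complex with one exchanged. Its ceiling was then 10.0% of the starting complex charged, lower than in the other flasks, so I put west last. With that ceiling, [starting complex] in west stays above 90.0% of its charge, and a molecule of incoming ligand faces a nearly constant partner, so I treated its passage into product as a pseudo-first-order decay with one apparent time constant τ, inversely proportional to [starting complex].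

I read τ from the zeta run, where the two complexes add to 101% at 30.0 h. After its last portion, the unconverted ligand, reckoned as charge minus product, fell from 0.235 M to 0.102 M between 20.0 h and 30.0 h; this is not free ligand, since it also counts any ligand gone some other way. That gave an apparent time constant, for passage into product, of 11.9 h at [starting complex] of 1.47 M. It is a reading, and each percentage in it carries a scatter of 1 percentage point.

Scaled to west:

τ = 8.81 h

unconverted share of a portion after time t = exp(−t/τ)

In the first instants of west, the first portion simply began this decay. In the middle the portions overlapped, since τ was longer than their spacing, and by my reckoning 50.6% of a portion was still unconverted when the next went in. At the end, the last portion, added at 18.0 h, had 12.0 h to run, which by my reckoning left 25.6% of it unconverted at 30 h.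

The quantity I carried was the catch share, the chance that a molecule of the whole charge has been taken by starting complex at the reading time, which is one minus the mean unconverted share of the portions:

catch share, west = 87.9%

complex with one exchanged, west = ceiling × catch share = 8.79%

The forecast gave north-west > south-east > north > north-east > west at 30 h and south-east > north-west > north-east > north > west at 5.0 d, with 38% for the first flask and 9.7% for the last, saying “west about 9.7, close to its 10% cap”.

The flask gave north-west > south-east > north-east > north > west at 30 h and south-east > north-west > north-east > north > west at 5.0 d, with 38.9% in north-west and 8.81% in west, where I had reckoned 8.79%.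

    complex with two exchanged + incoming ligand ⇌ leaving ligand + complex with three exchanged (K = 0.281, k = 0.00217 L mol⁻¹ min⁻¹)
    starting complex + incoming ligand ⇌ leaving ligand + complex with one exchanged (K = 24.0, k = 0.00131 L mol⁻¹ min⁻¹)
    complex with three exchanged + incoming ligand ⇌ leaving ligand + complex with four exchanged (K = 0.355, k = 0.00153 L mol⁻¹ min⁻¹)
    complex with one exchanged + incoming ligand ⇌ leaving ligand + complex with two exchanged (K = 0.430, k = 8.56 × 10⁻⁵ L mol⁻¹ min⁻¹)
    2 incoming ligand → self-condensation product (k = 0.00145 L mol⁻¹ min⁻¹)

The neighbouring flask was west with 0.080 M of incoming ligand. Its [starting complex] and its portion times stayed as they were, so I carried over τ and the catch share of 87.9%, now on a ceiling of 4.00%. That reckons to 3.52% of the starting complex charged as complex with one exchanged. The flask gave 3.66%, with 6.3% of its incoming ligand still free at 30 h.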